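**Strategy.** The route rests on cutting the bond between the aza-quaternary carbon common to rings A, B and C and the ring B/C fusion carbon. Ring A holds that quaternary carbon at C2 and the lactone-E-bearing carbon at C5, so it is treated as a 2,5-disubstituted pyrrole. One iridium-catalysed asymmetric allylic dearomatisation then closes cyclopentane ring C as a spiro-2H-pyrrole and sets both carbons of the new bond. The precursor is a 5-(silyloxymethyl)pyrrole whose C2 carries a CH2–C(ketal)–CH(Et) tether ending in an (E)-allylic methyl carbonate. Afterwards the vinyl group grows into ring B, the unmasked ketone into lactone D and the silyloxymethyl group into lactone E.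

Key step: step 9

Remark 1: the ethyl-bearing carbon comes from an α-ethyl β-keto ester, so compounds 4–14 are racemic there and are drawn without a descriptor. Compound 15 and later ones are drawn as the isomer with ethyl trans to the neighbouring fusion-carbon substituent, to which any ethyl epimer converges in step 12.
Remark 2: the hydroxymethyl group is carried as its tert-butyldiphenylsilyl (TBDPS) ether, which survives the acidic ketal cleavage of step 12.
Remark 3: the (Ra,R,R) ligand is assumed, from the usual facial model of these catalysts, to give the (R)-configured vinyl-bearing carbon; the antipodal ligand is used if the first run shows the opposite sense.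

Step 1
Reactants: 1 2-(1H-pyrrol-2-yl)acetonitrile; 2 ethyl 2-bromobutanoate
Product: 4 ethyl 2-ethyl-3-oxo-4-(1H-pyrrol-2-yl)butanoate, via enamino ester 3 (not isolated)
Conditions: Zn (Me3SiCl-activated), THF, reflux, slow addition of 2 (3 equiv); then 1 M HCl, THF, 0 °C
Reagents that add atoms: water, O
Why: Blaise reaction, in which the zinc enolate of 2 adds to the nitrile and brief acid hydrolysis of the enamino ester gives the β-keto ester; the pyrrole N–H only costs extra reagent.

Step 2
Reactants: 4 ethyl 2-ethyl-3-oxo-4-(1H-pyrrol-2-yl)butanoate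
Product: 6 ethyl 2-ethyl-4-(5-formyl-1H-pyrrol-2-yl)-3-oxobutanoate, via iminium chloride 5 (not isolated)
Conditions: (chloromethylene)dimethyliminium chloride (1.1 equiv), CH2Cl2, −20 to 0 °C; then aq. NaOAc, rt
Reagents that add atoms: (chloromethylene)dimethyliminium chloride, C[N+](C)=CCl.[Cl-]; water, O
Why: Vilsmeier–Haack formylation, fast at the free α-position of a 2-alkylpyrrole and slow at the keto ester enol at this temperature; the formyl group makes the ring acid-tolerant for step 3.

Step 3
Reactants: 6 ethyl 2-ethyl-4-(5-formyl-1H-pyrrol-2-yl)-3-oxobutanoate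
Product: 7 ethyl 2-{2-[(5-formyl-1H-pyrrol-2-yl)methyl]-1,3-dioxolan-2-yl}butanoate
Conditions: HOCH2CH2OH (5 equiv), TsOH·H2O (5 mol%), benzene, reflux, Dean–Stark
Reagents that add atoms: ethane-1,2-diol, OCCO
Why: acid-catalysed ketalisation of the keto group of a β-keto ester; the 2-formylpyrrole, a vinylogous formamide, neither oligomerises nor gives an acetal that survives aqueous work-up.

Step 4
Reactants: 7 formyl ketal ester
Product: 8 ethyl 2-{2-[(5-(hydroxymethyl)-1H-pyrrol-2-yl)methyl]-1,3-dioxolan-2-yl}butanoate
Conditions: NaBH4, EtOH, 0 °C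
Reagents that add atoms: none
Why: borohydride reduction of the aldehyde in the presence of the ester; the acid-sensitive pyrrolylmethanol is silylated without delay.

Step 5
Reactants: 8 pyrrolylmethanol
Product: 9 ethyl 2-{2-[(5-{[tert-butyl(diphenyl)silyl]oxymethyl}-1H-pyrrol-2-yl)methyl]-1,3-dioxolan-2-yl}butanoate
Conditions: t-BuPh2SiCl, imidazole, DMF, 0 °C to rt
Reagents that add atoms: tert-butyl(chloro)diphenylsilane, CC(C)(C)[Si](Cl)(c1ccccc1)c1ccccc1
Why: silyl ether formation at the primary alcohol under conditions that do not silylate the pyrrole nitrogen.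

Step 6
Reactants: 9 TBDPS-protected ketal ester; 10 triethyl phosphonoacetate
Product: 12 ethyl (E)-4-{2-[(5-{[tert-butyl(diphenyl)silyl]oxymethyl}-1H-pyrrol-2-yl)methyl]-1,3-dioxolan-2-yl}hex-2-enoate, via aldehyde 11 (not isolated)
Conditions: i-Bu2AlH (2.2 equiv), CH2Cl2, −78 °C; then 10/NaH in THF, −78 °C to rt
Reagents that add atoms: none
Why: one-pot partial ester reduction (the aluminium hemiacetal is held by the neighbouring ketal oxygen; one equivalent of hydride is spent on N–H) followed by Horner–Wadsworth–Emmons olefination, which should give the (E)-enoate.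

Step 7
Reactants: 12 (E)-enoate
Product: 13 (E)-4-{2-[(5-{[tert-butyl(diphenyl)silyl]oxymethyl}-1H-pyrrol-2-yl)methyl]-1,3-dioxolan-2-yl}hex-2-en-1-ol
Conditions: i-Bu2AlH (3.5 equiv), CH2Cl2, −78 °C; aq. potassium sodium tartrate work-up
Reagents that add atoms: none
Why: 1,2-reduction of the enoate to the (E)-allylic alcohol.

Step 8
Reactants: 13 allylic alcohol
Product: 14 (E)-4-{2-[(5-{[tert-butyl(diphenyl)silyl]oxymethyl}-1H-pyrrol-2-yl)methyl]-1,3-dioxolan-2-yl}hex-2-en-1-yl methyl carbonate (racemic cyclisation precursor)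
Conditions: ClCO2Me, pyridine, CH2Cl2, 0 °C
Reagents that add atoms: methyl chloroformate, COC(=O)Cl
Why: O-acylation of the allylic alcohol; the neutral pyrrole nitrogen is not acylated without a strong base.

Step 9
Reactants: 14 allylic carbonate precursor
Product: 15 vinyl spiro-2H-pyrrole, (5R,6R,7R)-2-{[tert-butyl(diphenyl)silyl]oxymethyl}-7-ethyl-6-vinyl-1-azaspiro[4.4]nona-1,3-dien-8-one ethylene ketal
Conditions: [Ir(cod)Cl]2 (2 mol%), (Ra,R,R)-BINOL-derived N,N-bis(1-phenylethyl)phosphoramidite (4 mol%, catalyst pre-formed with n-PrNH2), Cs2CO3 (1 equiv), THF, 50 °C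
Reagents that add atoms: none
Why: The cyclometalated iridium–phosphoramidite complex ionises the carbonate to a (π-allyl)iridium species, and the caesium pyrrolide attacks its substituted terminus through pyrrole C2, anti to the metal; the known reaction type is the iridium-catalysed intramolecular asymmetric allylic dearomatisation of 2,5-disubstituted pyrroles. Ring C closes in 5-exo mode on the inner allyl carbon, whereas attack through nitrogen or C3 would need a six-membered ring and attack at the outer terminus a seven-membered one, and the gem-disubstitution of the ketal carbon helps the five-ring closure. The vinyl-bearing carbon is set by the catalyst when the allyl face is chosen at ionisation, and the spiro carbon by the pyrrole face, which should turn the small ring nitrogen and not C3–H toward the vinyl group (vinyl cis to N). Because C2 becomes quaternary the ring cannot rearomatise, so the 2H-pyrrole should be isolable under these basic, acid-free conditions. The ethyl-bearing carbon is racemic: the (R)-antipode should be the matched one and give 15 with ethyl trans to vinyl, while the (S)-antipode should react more slowly, either to the ethyl epimer (which converges in step 12) or not at all.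

Step 10
Reactants: 15 vinyl spiro-2H-pyrrole; 16 methyl but-3-enoate
Product: 17 spiro-2H-pyrrole with an (E)-4-methoxy-4-oxobut-1-enyl group in place of vinyl
Conditions: 16 (5 equiv), second-generation Hoveyda–Grubbs catalyst (5 mol%), 1,4-benzoquinone (10 mol%), CH2Cl2, 40 °C
Reagents that add atoms: none
Why: olefin cross-metathesis between a hindered vinyl group that does not homodimerise and an excess of an unhindered partner; benzoquinone suppresses isomerisation of the β,γ-unsaturated ester, the ketimine nitrogen is shielded by the adjacent quaternary carbon, and the endocyclic C=C of the five-membered azadiene is not a metathesis substrate.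

Step 11
Reactants: 17 unsaturated ester
Product: 19 tricyclic lactam ketal (rings A, B, C), via amino ester 18 (not isolated)
Conditions: H2 (4 atm), Pd/C, MeOH, rt; filter; then 2-hydroxypyridine (0.2 equiv), toluene, 110 °C
Reagents that add atoms: none
Why: heterogeneous hydrogenation saturates both C=C bonds and the cyclic ketimine, hydrogen reaching the imine carbon from the ring-A face opposite the ester chain that sits under the C=N bond (this sets the ring-A stereocentre with CH2OSi cis to the fusion carbon), and the amino ester then closes seven-membered ring B by lactamisation.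

Step 12
Reactants: 19 tricyclic lactam ketal
Product: 20 tricyclic keto lactam
Conditions: 2 M HCl, THF, 40 °C
Reagents that add atoms: water, O
Why: acid hydrolysis of the dioxolane spares the TBDPS ether and the lactam; the lactam keeps nitrogen non-basic so the β-amino ketone cannot open by a retro-Mannich path, and acid-mediated enolisation equilibrates the ethyl-bearing carbon to the trans arrangement.

Step 13
Reactants: 20 tricyclic keto lactam; 21 ethyl glyoxylate
Product: 22 aldol adduct (ethyl 2-hydroxyacetate arm on the CH2 carbon between ketone and spiro carbon, cis to the ring-A CH2; carbinol carbon as a mixture)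
Conditions: LiN(i-Pr)2 (1.1 equiv), THF, −78 °C; 21 (freshly distilled monomer, 1.5 equiv), −78 °C; AcOH quench
Reagents that add atoms: none
Why: kinetic deprotonation at the CH2 α to the ketone (the other α-position is a tertiary C–H flanked by ethyl and the fusion carbon) and aldol addition to the highly electrophilic glyoxylate; the electrophile should enter anti to the pseudo-axial lactam nitrogen on the adjacent spiro carbon, and the configuration of the new carbinol carbon is irrelevant because it is re-set in step 16.

Step 14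
Reactants: 22 aldol adduct
Product: 24 α-hydroxy lactone (rings A–D), via diol ester 23 (not isolated)
Conditions: LiBH(s-Bu)3 (2.5 equiv), THF, −78 to 0 °C; AcOH quench
Reagents that add atoms: none
Why: the bulky hydride attacks the cyclopentanone from the face opposite its two cis α-substituents (ethyl and the hydroxy ester arm) to give the all-cis alkoxide, which lactonises onto the ethyl ester and closes cis-fused ring D.

Step 15
Reactants: 24 α-hydroxy lactone
Product: 25 α-(tert-butyldimethylsilyloxy) lactone
Conditions: t-BuMe2SiOTf, 2,6-lutidine, CH2Cl2, 0 °C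
Reagents that add atoms: tert-butyldimethylsilyl triflate, CC(C)(C)[Si](C)(C)OS(=O)(=O)C(F)(F)F
Why: silylation of the secondary α-hydroxy lactone so that the lactone can be enolised with one equivalent of base.

Step 16
Reactants: 25 α-silyloxy lactone
Product: 26 α-methyl-α-silyloxy lactone (methyl on the convex face, cis to the ring-fusion hydrogens)
Conditions: KN(SiMe3)2 (1.2 equiv), THF, −78 °C; MeI, −78 to −40 °C
Reagents that add atoms: iodomethane, CI
Why: enolate alkylation, in which the silazide enolises the lactone but not the tertiary lactam and iodomethane adds to the convex face of the cis-fused bicycle, away from ring C and the ring-A CH2, setting the quaternary carbon with methyl exo and oxygen endo.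

Step 17
Reactants: 26 bis-silyl ether
Product: 27 diol (primary alcohol on ring A, tertiary alcohol on lactone D)
Conditions: Bu4NF (4 equiv), AcOH (4 equiv), THF, rt to 45 °C
Reagents that add atoms: none
Why: fluoride cleaves both silyl ethers, with acetic acid buffering the alkoxides so the lactone is not opened.

Step 18
Reactants: 27 diol
Product: 28 carboxylic acid on ring A
Conditions: TEMPO (0.2 equiv), PhI(OAc)2 (2.5 equiv), MeCN/H2O (1:1), rt
Reagents that add atoms: water, O
Why: oxoammonium (TEMPO) oxidation of the primary alcohol through the aldehyde hydrate to the acid; the tertiary alcohol, lactam and lactone are inert.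

Step 19
Reactants: 28 carboxylic acid
Product: 29 S-ethyl thioester
Conditions: EtSH (3 equiv), dicyclohexylcarbodiimide, 4-(dimethylamino)pyridine (0.1 equiv), CH2Cl2, 0 °C
Reagents that add atoms: ethanethiol, CCS
Why: Steglich-type thioesterification; the hindered tertiary alcohol is not acylated and the thiol traps the activated acid quickly enough to protect the α-stereocentre.

Step 20
Reactants: 30 methyl (R)-3-bromo-2-methylpropanoate
Product: 31 [(R)-3-methoxy-2-methyl-3-oxopropyl]zinc bromide
Conditions: Zn dust, I2 (5 mol%), N,N-dimethylacetamide, 70 °C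
Reagents that add atoms: zinc, [Zn]
Why: direct insertion of zinc into the primary C–Br bond gives the β-zincated ester and leaves the α-methyl stereocentre untouched.

Step 21
Reactants: 29 S-ethyl thioester; 31 alkylzinc bromide
Product: 32 γ-keto ester (ring A–C(=O)–CH2–CH(CH3)–CO2Me)
Conditions: 31 (2.5 equiv), PdCl2(PPh3)2 (5 mol%), toluene/N,N-dimethylacetamide, rt; dilute HCl work-up
Reagents that add atoms: none
Why: Fukuyama coupling of the thioester with the alkylzinc reagent gives the ketone under neutral conditions that tolerate lactone, lactam and free hydroxyl and do not epimerise the α-amido centre.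

Step 22
Reactants: 32 γ-keto ester
Product: 34 bis-lactone lactam (rings A–E), via hydroxy ester 33 (not isolated)
Conditions: LiBH(s-Bu)3 (2.2 equiv), THF, −78 °C; then AcOH, rt
Reagents that add atoms: none
Why: Felkin–Anh reduction of the α-amido ketone by the bulky hydride, anti to the C–N bond, should give the syn amino alcohol arrangement, and the alkoxide lactonises onto the methyl ester to close ring E, whose methyl-bearing carbon comes unchanged from 30.

Step 23
Reactants: 34 bis-lactone lactam
Product: 35 target CNP0260919.3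
Conditions: RhH(CO)(PPh3)3 (2 mol%), Ph2SiH2 (3 equiv), THF, rt; then 1 M HCl/MeOH, rt; NaHCO3 work-up
Reagents that add atoms: none
Why: rhodium-catalysed hydrosilylation reduces tertiary amides, lactams included, to amines while esters and lactones are left alone; mild acid removes any silyl group taken up by the tertiary alcohol.

**Compound list**

1 | 2-(1H-pyrrol-2-yl)acetonitrile | N#CCc1ccc[nH]1 | starting material
2 | ethyl 2-bromobutanoate (racemic) | CCC(Br)C(=O)OCC | starting material
3 | ethyl (Z)-3-amino-2-ethyl-4-(1H-pyrrol-2-yl)but-2-enoate (zinc-bound in the flask) | CCOC(=O)/C(CC)=C(\N)Cc1ccc[nH]1 | intermediate (not isolated)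
4 | ethyl 2-ethyl-3-oxo-4-(1H-pyrrol-2-yl)butanoate (racemic) | CCOC(=O)C(CC)C(=O)Cc1ccc[nH]1 | intermediate
5 | {[5-(4-ethoxy-3-ethyl-2,4-dioxobutyl)-1H-pyrrol-2-yl]methylidene}dimethylammonium chloride | CCOC(=O)C(CC)C(=O)Cc1ccc(C=[N+](C)C)[nH]1.[Cl-] | intermediate (not isolated)
6 | ethyl 2-ethyl-4-(5-formyl-1H-pyrrol-2-yl)-3-oxobutanoate (racemic) | CCOC(=O)C(CC)C(=O)Cc1ccc(C=O)[nH]1 | intermediate
7 | ethyl 2-{2-[(5-formyl-1H-pyrrol-2-yl)methyl]-1,3-dioxolan-2-yl}butanoate (racemic) | CCOC(=O)C(CC)C1(Cc2ccc(C=O)[nH]2)OCCO1 | intermediate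
8 | ethyl 2-{2-[(5-(hydroxymethyl)-1H-pyrrol-2-yl)methyl]-1,3-dioxolan-2-yl}butanoate (racemic) | CCOC(=O)C(CC)C1(Cc2ccc(CO)[nH]2)OCCO1 | intermediate
9 | ethyl 2-{2-[(5-{[tert-butyl(diphenyl)silyl]oxymethyl}-1H-pyrrol-2-yl)methyl]-1,3-dioxolan-2-yl}butanoate (racemic) | CCOC(=O)C(CC)C1(Cc2ccc(CO[Si](c3ccccc3)(c3ccccc3)C(C)(C)C)[nH]2)OCCO1 | intermediate
10 | triethyl phosphonoacetate | CCOC(=O)CP(=O)(OCC)OCC | starting material
11 | 2-{2-[(5-{[tert-butyl(diphenyl)silyl]oxymethyl}-1H-pyrrol-2-yl)methyl]-1,3-dioxolan-2-yl}butanal (racemic) | CCC(C=O)C1(Cc2ccc(CO[Si](c3ccccc3)(c3ccccc3)C(C)(C)C)[nH]2)OCCO1 | intermediate (not isolated)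
12 | ethyl (E)-4-{2-[(5-{[tert-butyl(diphenyl)silyl]oxymethyl}-1H-pyrrol-2-yl)methyl]-1,3-dioxolan-2-yl}hex-2-enoate (racemic) | CCOC(=O)/C=C/C(CC)C1(Cc2ccc(CO[Si](c3ccccc3)(c3ccccc3)C(C)(C)C)[nH]2)OCCO1 | intermediate
13 | (E)-4-{2-[(5-{[tert-butyl(diphenyl)silyl]oxymethyl}-1H-pyrrol-2-yl)methyl]-1,3-dioxolan-2-yl}hex-2-en-1-ol (racemic) | CCC(/C=C/CO)C1(Cc2ccc(CO[Si](c3ccccc3)(c3ccccc3)C(C)(C)C)[nH]2)OCCO1 | intermediate
14 | (E)-4-{2-[(5-{[tert-butyl(diphenyl)silyl]oxymethyl}-1H-pyrrol-2-yl)methyl]-1,3-dioxolan-2-yl}hex-2-en-1-yl methyl carbonate (racemic; cyclisation precursor) | CCC(/C=C/COC(=O)OC)C1(OCCO1)Cc1ccc(CO[Si](c2ccccc2)(c2ccccc2)C(C)(C)C)[nH]1 | intermediate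
15 | (5R,6R,7R)-2-{[tert-butyl(diphenyl)silyl]oxymethyl}-7-ethyl-6-vinyl-1-azaspiro[4.4]nona-1,3-dien-8-one ethylene ketal (vinyl cis to N, ethyl trans to vinyl) | CC[C@H]1C2(OCCO2)C[C@@]3(C=CC(CO[Si](c4ccccc4)(c4ccccc4)C(C)(C)C)=N3)[C@@H]1C=C | intermediate
16 | methyl but-3-enoate | C=CCC(=O)OC | starting material
17 | methyl (E)-4-[spiro-2H-pyrrol-6-yl]but-3-enoate (15 with CH=CH–CH2–CO2Me in place of vinyl, same configuration) | CC[C@H]1C2(OCCO2)C[C@@]3(C=CC(CO[Si](c4ccccc4)(c4ccccc4)C(C)(C)C)=N3)[C@@H]1/C=C/CC(=O)OC | intermediate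
18 | saturated amino ester (1-azaspiro[4.4]nonane; CH2OTBDPS on ring A cis to the butanoate-bearing carbon; methyl butanoate chain cis to N on ring C) | CC[C@H]1C2(OCCO2)C[C@@]3(CC[C@@H](CO[Si](c4ccccc4)(c4ccccc4)C(C)(C)C)N3)[C@@H]1CCCC(=O)OC | intermediate (not isolated)
19 | tricyclic lactam ketal (pyrrolidine A, azepan-2-one B and cyclopentane C sharing the aza-quaternary carbon; B/C cis-fused; ethyl trans to the ring-B CH2; ethylene ketal next to the ethyl-bearing carbon; CH2OTBDPS on ring A) | CC[C@H]1C4(OCCO4)C[C@]23CC[C@@H](CO[Si](c5ccccc5)(c5ccccc5)C(C)(C)C)N2C(=O)CCC[C@H]13 | intermediate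
20 | tricyclic keto lactam (19 with C=O in place of the ketal) | CC[C@H]1C(=O)C[C@]23CC[C@@H](CO[Si](c4ccccc4)(c4ccccc4)C(C)(C)C)N2C(=O)CCC[C@H]13 | intermediate
21 | ethyl glyoxylate | CCOC(=O)C=O | starting material
22 | aldol adduct (CH(OH)CO2Et arm on the carbon between ketone and spiro carbon, trans to N; carbinol epimers) | CC[C@H]1C(=O)[C@@H](C(O)C(=O)OCC)[C@]23CC[C@@H](CO[Si](c4ccccc4)(c4ccccc4)C(C)(C)C)N2C(=O)CCC[C@H]13 | intermediate
23 | diol ester (ring-C alcohol cis to ethyl and to the hydroxy ester arm) | CC[C@H]1[C@@H](O)[C@@H](C(O)C(=O)OCC)[C@]23CC[C@@H](CO[Si](c4ccccc4)(c4ccccc4)C(C)(C)C)N2C(=O)CCC[C@H]13 | intermediate (not isolated)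
24 | α-hydroxy lactone (cis-fused lactone D on ring C; carbinol epimers) | CC[C@H]1[C@H]2OC(=O)C(O)[C@H]2[C@]23CC[C@@H](CO[Si](c4ccccc4)(c4ccccc4)C(C)(C)C)N2C(=O)CCC[C@H]13 | intermediate
25 | α-(tert-butyldimethylsilyloxy) lactone | CC[C@H]1[C@H]2OC(=O)C(O[Si](C)(C)C(C)(C)C)[C@H]2[C@]23CC[C@@H](CO[Si](c4ccccc4)(c4ccccc4)C(C)(C)C)N2C(=O)CCC[C@H]13 | intermediate
26 | α-methyl-α-(tert-butyldimethylsilyloxy) lactone (methyl cis to the ring-fusion hydrogens) | CC[C@H]1[C@H]2OC(=O)[C@@](C)(O[Si](C)(C)C(C)(C)C)[C@H]2[C@]23CC[C@@H](CO[Si](c4ccccc4)(c4ccccc4)C(C)(C)C)N2C(=O)CCC[C@H]13 | intermediate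
27 | diol (ring-A CH2OH; tertiary α-hydroxy-α-methyl lactone D; lactam) | CC[C@H]1[C@H]2OC(=O)[C@@](C)(O)[C@H]2[C@]23CC[C@@H](CO)N2C(=O)CCC[C@H]13 | intermediate
28 | ring-A carboxylic acid | CC[C@H]1[C@H]2OC(=O)[C@@](C)(O)[C@H]2[C@]23CC[C@@H](C(=O)O)N2C(=O)CCC[C@H]13 | intermediate
29 | ring-A S-ethyl thioester | CC[C@H]1[C@H]2OC(=O)[C@@](C)(O)[C@H]2[C@]23CC[C@@H](C(=O)SCC)N2C(=O)CCC[C@H]13 | intermediate
30 | methyl (R)-3-bromo-2-methylpropanoate | BrC[C@H](C)C(=O)OC | starting material
31 | [(R)-3-methoxy-2-methyl-3-oxopropyl]zinc bromide | Br[Zn]C[C@H](C)C(=O)OC | intermediate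
32 | γ-keto ester (ring A–C(=O)–CH2–CH(CH3)–CO2Me) | CC[C@H]1[C@H]2OC(=O)[C@@](C)(O)[C@H]2[C@]23CC[C@@H](C(=O)C[C@H](C)C(=O)OC)N2C(=O)CCC[C@H]13 | intermediate
33 | γ-hydroxy ester (carbinol syn to the ring-A nitrogen) | CC[C@H]1[C@H]2OC(=O)[C@@](C)(O)[C@H]2[C@]23CC[C@@H]([C@@H](O)C[C@H](C)C(=O)OC)N2C(=O)CCC[C@H]13 | intermediate (not isolated)
34 | bis-lactone lactam (rings A–E, ring-B carbonyl still present) | CC[C@H]1[C@H]2OC(=O)[C@@](C)(O)[C@H]2[C@]23CC[C@@H]([C@@H]4C[C@H](C)C(=O)O4)N2C(=O)CCC[C@H]13 | intermediate
35 | CNP0260919.3 (ethyl-bearing C R; lactone-D O-bearing C R; carbinol C S; adjacent ring-C/D fusion C S; aza-quaternary C R; B/C fusion C R; ring-A CH S; lactone-E O-bearing C S; lactone-E methyl-bearing C S) | CC[C@H]1[C@H]2OC(=O)[C@@](C)(O)[C@H]2[C@]23CC[C@@H]([C@@H]4C[C@H](C)C(=O)O4)N2CCCC[C@H]13 | target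

**Step count.** Total: 23 steps. Longest linear sequence: 22 steps (steps 1–19 and 21–23; step 20 is a one-step branch).

**Steps most likely to fail**

1. Step 9. What may go wrong: loss of catalyst control because the racemic ethyl-bearing centre sits next to the allyl terminus, so that the mismatched antipode cyclises with the wrong facial sense and erodes enantiopurity; closure through nitrogen or through the other pyrrole face may also compete. Fallback: remove the mismatch before the cyclisation. It sets out from 7: saponification (LiOH, THF/H2O) gives the racemic acid F1, which is resolved by crystallisation of its salt with one antipode of 1-phenylethylamine to the (S)-acid F2. Re-esterification (EtI, K2CO3, DMF) comes back to the route at 7, now as a single antipode. This is taken through steps 4–8, with the olefination of step 6 run with LiCl and an amine base so that the α-centre of the aldehyde is kept. Step 9 then runs in the matched, substrate-reinforced sense to 15.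

2. Step 13. What may go wrong: enolisation toward the ethyl-bearing carbon, or entry of the electrophile on the nitrogen face of the enolate. Fallback: it sets out from 20. Condensation with 21 (piperidinium acetate, toluene, 80 °C) can only take place at the CH2 and gives the alkylidene keto ester F3. Hydrogenation (H2, Pd/C, EtOAc) then delivers hydrogen from the face an electrophile would have used, so the acetate arm ends on the opposite face, giving the keto ester F4. Reduction with LiBH(s-Bu)3 gives the cis-fused lactone F5, and enolate hydroxylation (KN(SiMe3)2, 2-(phenylsulfonyl)-3-phenyloxaziridine, THF, −78 °C) comes back to the route at 24.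

3. Step 10. What may go wrong: slow metathesis at the hindered vinyl group, with isomerisation and self-metathesis of the butenoate taking over. Fallback: it sets out from 15. Hydroboration–oxidation of the vinyl group (9-borabicyclo[3.3.1]nonane, THF; then NaBO3) gives the primary alcohol F6, Dess–Martin oxidation (NaHCO3-buffered) gives the aldehyde F7, and Wittig olefination with Ph3P=CHCO2Me gives the enoate F8. Hydrogenation and lactamisation exactly as in step 11 then come back to the route at 19.

**Further compounds**

F1 | step 9 | 2-{2-[(5-formyl-1H-pyrrol-2-yl)methyl]-1,3-dioxolan-2-yl}butanoic acid (racemic) | CCC(C(=O)O)C1(OCCO1)Cc1ccc(C=O)[nH]1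
F2 | step 9 | (S)-2-{2-[(5-formyl-1H-pyrrol-2-yl)methyl]-1,3-dioxolan-2-yl}butanoic acid | CC[C@H](C(=O)O)C1(OCCO1)Cc1ccc(C=O)[nH]1
F3 | step 13 | alkylidene keto ester (ethoxycarbonylmethylidene on the carbon between ketone and spiro carbon; alkene geometry not controlled) | CC[C@H]1C(=O)C(=CC(=O)OCC)[C@]23CC[C@@H](CO[Si](c4ccccc4)(c4ccccc4)C(C)(C)C)N2C(=O)CCC[C@H]13
F4 | step 13 | keto ester (CH2CO2Et arm trans to N) | CC[C@H]1C(=O)[C@@H](CC(=O)OCC)[C@]23CC[C@@H](CO[Si](c4ccccc4)(c4ccccc4)C(C)(C)C)N2C(=O)CCC[C@H]13
F5 | step 13 | cis-fused lactone D without α-substituents | CC[C@H]1[C@H]2OC(=O)C[C@H]2[C@]23CC[C@@H](CO[Si](c4ccccc4)(c4ccccc4)C(C)(C)C)N2C(=O)CCC[C@H]13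
F6 | step 10 | primary alcohol (2-hydroxyethyl in place of vinyl in 15) | CC[C@H]1C2(OCCO2)C[C@@]3(C=CC(CO[Si](c4ccccc4)(c4ccccc4)C(C)(C)C)=N3)[C@@H]1CCO
F7 | step 10 | aldehyde (2-oxoethyl in place of vinyl in 15) | CC[C@H]1C2(OCCO2)C[C@@]3(C=CC(CO[Si](c4ccccc4)(c4ccccc4)C(C)(C)C)=N3)[C@@H]1CC=O
F8 | step 10 | methyl (E)-4-[spiro-2H-pyrrol-6-yl]but-2-enoate | CC[C@H]1C2(OCCO2)C[C@@]3(C=CC(CO[Si](c4ccccc4)(c4ccccc4)C(C)(C)C)=N3)[C@@H]1C/C=C/C(=O)OC
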